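**Plan**

1. Cuts (germacranolide numbering: C6 lactone carbinol, C7 ring-fusion carbon, C8 acyloxy carbon, C9 ketone, C11/C12/C13 lactone α-carbon/carbonyl/methylene): the C8–O ester; C9–C10 of the ten-membered ring; C7–C11 of the butanolide (C11/C12 from a phosphonoacetate on O6, C13 from formaldehyde); C6–C7 (alkynylation of an enal); C1=C10 (iodo-olefination).
2. Forward: neryl acetate (it carries the Z C4=C5 alkene) → Z,Z-iodo-enal → C6 alkynylation, semihydrogenation, epoxidation → butanolide ring first (C7–C11) → ten-membered ring second (C9–C10) → enone → ester.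
3. Enabling feature: C8 bears oxygen on the carbon next to C7, so C7/C8 is a latent cis-epoxide, and O6 sits three atoms from C11. A carbanion on the O6 ester should open the epoxide at C7 in the 5-exo mode, closing the five-membered lactone and freeing O8.
4. Stereochemistry: C6 from catalytic asymmetric alkynylation; C7 and C8 from a tartrate-controlled epoxidation (C7 by SN2 inversion, which gives the cis ring fusion; C8 by retention); the epoxyangelate centres from a second tartrate-controlled epoxidation; both ring alkenes Z from nerol and from the iodo-ylide.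

Key step: step 10

Assumption: the (R,R)-ProPhenol ligand is taken to give the (S)-carbinol in step 5; if the sense of induction proves opposite, the (S,S)-ligand is used instead.
Assumption: locants C1–C15 in the text follow germacranolide numbering as defined in the plan.

**Route**

Step 1
Reactants: 1 neryl acetate
Product: 3 (2Z)-3-methyl-6-oxohex-2-en-1-yl acetate, via ozonide 2 (not isolated)
Conditions: O3 (1 equiv, Sudan Red 7B end-point), CH2Cl2, −78 °C; then Me2S, −78 → 23 °C
Reagents that add atoms: ozone, [O-][O+]=O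
Why: Ozonolysis with reductive work-up should cleave the electron-rich 6,7-alkene selectively, because the 2,3-alkene is deactivated by the allylic acetate, and it leaves the Z geometry untouched.

Step 2
Reactants: 3 (2Z)-3-methyl-6-oxohex-2-en-1-yl acetate
Product: 4 (2Z,6Z)-7-iodo-3-methylocta-2,6-dien-1-yl acetate
Conditions: EtPPh3I, n-BuLi, THF, 0 °C; I2, −78 °C; NaHMDS, −20 °C; then 3, −78 → −20 °C
Reagents that add atoms: ethyltriphenylphosphonium iodide, CC[P+](c1ccccc1)(c1ccccc1)c1ccccc1.[I-]; iodine, II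
Why: The Stork–Zhao-type Wittig olefination with the iodo-ylide Ph3P=C(I)CH3 should give the (Z)-2-iodo-2-alkene (iodine cis to the chain) under kinetic control at low temperature, faster than any attack on the acetate.

Step 3
Reactants: 4 (2Z,6Z)-7-iodo-3-methylocta-2,6-dien-1-yl acetate
Product: 5 (2Z,6Z)-7-iodo-3-methylocta-2,6-dien-1-ol
Conditions: K2CO3 (cat.), MeOH, 0 → 23 °C
Reagents that add atoms: none
Why: Base-catalysed transesterification should free the allylic alcohol without touching the alkenyl iodide or either alkene.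

Step 4
Reactants: 5 (2Z,6Z)-7-iodo-3-methylocta-2,6-dien-1-ol
Product: 6 (2Z,6Z)-7-iodo-3-methylocta-2,6-dienal
Conditions: TEMPO (cat.), PhI(OAc)2, MeCN/pH 7 buffer, 0 °C
Reagents that add atoms: none
Why: The oxoammonium (TEMPO) oxidation of the primary allylic alcohol runs near neutrality, as in the oxidation of nerol to neral, so the Z-enal should not isomerise.

Step 5
Reactants: 6 (2Z,6Z)-7-iodo-3-methylocta-2,6-dienal; 7 trimethyl(prop-2-yn-1-yloxy)silane
Product: 10 (4S,5Z,9Z)-10-iodo-6-methylundeca-5,9-dien-2-yne-1,4-diol, via zinc acetylide 8 (not isolated), via silyl ether adduct 9 (not isolated)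
Conditions: Me2Zn, (R,R)-ProPhenol (cat.), Ph3P=O (cat.), toluene, 0–4 °C; aqueous NH4Cl work-up; then K2CO3, MeOH, 0 °C
Reagents that add atoms: none
Why: The zinc–ProPhenol-catalysed enantioselective alkynylation of an α,β-unsaturated aldehyde should deliver the alkynyl group to one carbonyl face and set the C6 carbinol as S, and the labile trimethylsilyl ether is methanolysed in the same operation.

Step 6
Reactants: 10 (4S,5Z,9Z)-10-iodo-6-methylundeca-5,9-dien-2-yne-1,4-diol
Product: 11 (2Z,4R,5Z,9Z)-10-iodo-6-methylundeca-2,5,9-triene-1,4-diol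
Conditions: H2 (1 atm, one equivalent), Pd/CaCO3 poisoned with Pb(OAc)2 (Lindlar catalyst), quinoline, EtOAc, 0 °C
Reagents that add atoms: none
Why: Lindlar semihydrogenation adds hydrogen syn to the activated 2-yne-1,4-diol to give the Z alkene, and the poisoned catalyst at low temperature is expected to spare the hindered trisubstituted alkene and alkenyl iodide (the C6 descriptor changes only because the priorities change).

Step 7
Reactants: 11 (2Z,4R,5Z,9Z)-10-iodo-6-methylundeca-2,5,9-triene-1,4-diol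
Product: 12 (1S,2Z,6Z)-1-[(2R,3S)-3-(hydroxymethyl)oxiran-2-yl]-7-iodo-3-methylocta-2,6-dien-1-ol
Conditions: Ti(OiPr)4 (1.1 equiv), L-(+)-diethyl tartrate (1.3 equiv), t-BuOOH (anhydrous, in decane), 4 Å MS, CH2Cl2, −20 °C; aqueous tartaric acid work-up
Reagents that add atoms: tert-butyl hydroperoxide, CC(C)(C)OO
Why: In this Sharpless asymmetric epoxidation the primary allylic alcohol directs oxygen only to C7=C8, and L-(+)-tartrate should deliver it to the face that gives the (2S,3R)-cis-epoxy alcohol pattern, which is also the face syn to the small secondary hydroxyl and anti to the dienyl chain in the conformer of least 1,3-allylic strain (matched case); the Z-substituted secondary allylic alcohol should react far more slowly.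

Step 8
Reactants: 12 (1S,2Z,6Z)-1-[(2R,3S)-3-(hydroxymethyl)oxiran-2-yl]-7-iodo-3-methylocta-2,6-dien-1-ol
Product: 13 (1S,2Z,6Z)-7-iodo-3-methyl-1-[(2R,3S)-3-{[(triethylsilyl)oxy]methyl}oxiran-2-yl]octa-2,6-dien-1-ol
Conditions: Et3SiCl (1.05 equiv), imidazole, CH2Cl2, −78 °C
Reagents that add atoms: chlorotriethylsilane, CC[Si](Cl)(CC)CC
Why: Kinetic silylation should take the unhindered primary hydroxyl over the hindered secondary one, and imidazole is too weak a base to start a Payne rearrangement.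

Step 9
Reactants: 13 (1S,2Z,6Z)-7-iodo-3-methyl-1-[(2R,3S)-3-{[(triethylsilyl)oxy]methyl}oxiran-2-yl]octa-2,6-dien-1-ol; 14 2-(diethoxyphosphoryl)acetic acid
Product: 15 (1S,2Z,6Z)-7-iodo-3-methyl-1-[(2R,3S)-3-{[(triethylsilyl)oxy]methyl}oxiran-2-yl]octa-2,6-dien-1-yl 2-(diethoxyphosphoryl)acetate
Conditions: DCC, DMAP (cat.), CH2Cl2, 0 → 23 °C
Reagents that add atoms: none
Why: Steglich esterification acylates the secondary alcohol at oxygen, so C6 keeps its configuration and the epoxide is not exposed to acid or strong base.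

Step 10
Reactants: 15 (1S,2Z,6Z)-7-iodo-3-methyl-1-[(2R,3S)-3-{[(triethylsilyl)oxy]methyl}oxiran-2-yl]octa-2,6-dien-1-yl 2-(diethoxyphosphoryl)acetate
Product: 17 (4R,5S)-4-[(1R)-1-hydroxy-2-[(triethylsilyl)oxy]ethyl]-5-[(1Z,5Z)-6-iodo-2-methylhepta-1,5-dien-1-yl]-3-methylideneoxolan-2-one, via phosphono lactone 16 (not isolated)
Conditions: LiCl, DBU (1.2 equiv), MeCN, 23 → 50 °C; then (CH2O)n, 0 → 23 °C
Reagents that add atoms: formaldehyde (as paraformaldehyde), C=O
Why: Proposed new method: DBU/LiCl deprotonates the phosphonoacetate, the lithium-chelated carbanion C11 opens the lithium-activated cis-epoxide at C7 in an intramolecular SN2 reaction, the C8 alkoxide is protonated at once by the amidinium ion or by the more acidic phosphono lactone, and the resulting phosphonate anion is olefinated by formaldehyde (Horner–Wadsworth–Emmons) to the exocyclic methylene. The closest known reaction types are the telescoped intramolecular Michael addition/olefination of phosphonoacetates of γ-hydroxy enones, the 5-exo opening at C2 of 2,3-epoxy alcohol carbamates by the tethered nitrogen, and the opening of epoxides by phosphonoacetate anions to α-phosphono-γ-lactones. The butanolide ring closes in the 5-exo-tet mode, with the carbanion entering anti to the C7–O bond. C7 is set by inversion and C8 keeps its oxygen with retention, so both come from the tartrate-controlled epoxide, and the threo relation of O6 to the epoxide becomes the cis ring fusion (H6 and H7 cis). The step needs attack at C7 (5-exo) over C8 (6-endo) and C- over O-alkylation: the three-atom O6–C12–C11 tether favours the five-membered transition state, C8 is shielded and inductively deactivated by the silyloxymethyl group, and the soft doubly stabilised carbanion alkylates at carbon. One equivalent of a weak base should keep the C8 alkoxide too short-lived to shift the silyl group or to translactonise.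

Step 11
Reactants: 17 (4R,5S)-4-[(1R)-1-hydroxy-2-[(triethylsilyl)oxy]ethyl]-5-[(1Z,5Z)-6-iodo-2-methylhepta-1,5-dien-1-yl]-3-methylideneoxolan-2-one
Product: 18 (4S,5S)-4-[(1R)-1-[(tert-butyldimethylsilyl)oxy]-2-[(triethylsilyl)oxy]ethyl]-5-[(1Z,5Z)-6-iodo-2-methylhepta-1,5-dien-1-yl]-3-methylideneoxolan-2-one
Conditions: TBSOTf, 2,6-lutidine, CH2Cl2, −78 → 0 °C
Reagents that add atoms: tert-butyldimethylsilyl trifluoromethanesulfonate, CC(C)(C)[Si](C)(C)OS(=O)(=O)C(F)(F)F
Why: Silylation with the silyl triflate and a hindered pyridine protects the C8 hydroxyl without alkoxide formation, so neither translactonisation nor addition to the methylene lactone should occur (the C7 descriptor changes only because the priorities change).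

Step 12
Reactants: 18 (4S,5S)-4-[(1R)-1-[(tert-butyldimethylsilyl)oxy]-2-[(triethylsilyl)oxy]ethyl]-5-[(1Z,5Z)-6-iodo-2-methylhepta-1,5-dien-1-yl]-3-methylideneoxolan-2-one
Product: 20 (2R)-2-[(tert-butyldimethylsilyl)oxy]-2-[(2S,3S)-2-[(1Z,5Z)-6-iodo-2-methylhepta-1,5-dien-1-yl]-4-methylidene-5-oxooxolan-3-yl]acetaldehyde, via alkoxysulfonium salt 19 (not isolated)
Conditions: (COCl)2, DMSO, CH2Cl2, −78 → −40 °C; then Et3N, −78 → 0 °C
Reagents that add atoms: none
Why: Swern conditions oxidise a primary triethylsilyl ether directly to the aldehyde (oxidative desilylation) while the secondary tert-butyldimethylsilyl ether survives, and the low temperature should prevent epimerisation at C8.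

Step 13
Reactants: 20 (2R)-2-[(tert-butyldimethylsilyl)oxy]-2-[(2S,3S)-2-[(1Z,5Z)-6-iodo-2-methylhepta-1,5-dien-1-yl]-4-methylidene-5-oxooxolan-3-yl]acetaldehyde
Product: 22 (3aS,4R,6Z,10Z,11aS)-4-[(tert-butyldimethylsilyl)oxy]-5-hydroxy-6,10-dimethyl-3-methylidene-3a,4,5,8,9,11a-hexahydrocyclodeca[b]furan-2(3H)-one (both C5 epimers), via alkenylchromium 21 (not isolated)
Conditions: CrCl2 (excess), NiCl2 (cat.), DMSO/THF, 23 °C, slow addition at high dilution
Reagents that add atoms: none
Why: In the Nozaki–Hiyama–Kishi reaction the NiCl2-catalysed insertion gives the alkenylchromium with retention of the Z geometry, and it should add to the aldehyde intramolecularly because the cis-disubstituted lactone and the two Z alkenes hold the chain ends close; the new C9 carbinol centre is removed in the next step.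

Step 14
Reactants: 22 (3aS,4R,6Z,10Z,11aS)-4-[(tert-butyldimethylsilyl)oxy]-5-hydroxy-6,10-dimethyl-3-methylidene-3a,4,5,8,9,11a-hexahydrocyclodeca[b]furan-2(3H)-one
Product: 23 (3aS,4R,6Z,10Z,11aS)-4-[(tert-butyldimethylsilyl)oxy]-6,10-dimethyl-3-methylidene-3a,4,8,9-tetrahydrocyclodeca[b]furan-2,5(3H,11aH)-dione
Conditions: Dess–Martin periodinane, NaHCO3, CH2Cl2, 0 → 23 °C
Reagents that add atoms: none
Why: Buffered Dess–Martin oxidation should convert both epimeric allylic alcohols into the single Z enone without disturbing the α-silyloxy centre.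

Step 15
Reactants: 23 (3aS,4R,6Z,10Z,11aS)-4-[(tert-butyldimethylsilyl)oxy]-6,10-dimethyl-3-methylidene-3a,4,8,9-tetrahydrocyclodeca[b]furan-2,5(3H,11aH)-dione
Product: 24 (3aR,4R,6Z,10Z,11aS)-4-hydroxy-6,10-dimethyl-3-methylidene-3a,4,8,9-tetrahydrocyclodeca[b]furan-2,5(3H,11aH)-dione
Conditions: HF·pyridine, pyridine, THF, 0 → 23 °C
Reagents that add atoms: none
Why: Buffered fluoride-mediated desilylation works without base, so C8 (α to the ketone) should not epimerise and the lactone should not open (the C3a descriptor changes only because the priorities change).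

Step 16
Reactants: 25 angelic acid
Product: 26 (2Z)-2-methylbut-2-en-1-ol
Conditions: LiAlH4, Et2O, 0 °C; aqueous work-up
Reagents that add atoms: none
Why: Hydride reduction of the carboxylic acid is a 1,2-reduction and should keep the Z geometry.

Step 17
Reactants: 26 (2Z)-2-methylbut-2-en-1-ol
Product: 27 [(2R,3S)-2,3-dimethyloxiran-2-yl]methanol
Conditions: Ti(OiPr)4 (cat.), D-(−)-diethyl tartrate (cat.), t-BuOOH, 4 Å MS, CH2Cl2, −20 °C
Reagents that add atoms: tert-butyl hydroperoxide, CC(C)(C)OO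
Why: Sharpless asymmetric epoxidation with D-(−)-tartrate should deliver oxygen to the face of the Z trisubstituted allylic alcohol that gives the (2R,3S)-epoxy alcohol, the two methyl groups staying trans.

Step 18
Reactants: 27 [(2R,3S)-2,3-dimethyloxiran-2-yl]methanol
Product: 28 (2S,3S)-2,3-dimethyloxirane-2-carboxylic acid
Conditions: RuCl3·xH2O (cat.), NaIO4, MeCN/CCl4/H2O, 0 → 23 °C
Reagents that add atoms: water, O
Why: RuO4 generated in situ oxidises the primary alcohol through the aldehyde hydrate to the acid without touching the epoxide centres (the C2 descriptor changes only because the priorities change).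

Step 19
Reactants: 24 (3aR,4R,6Z,10Z,11aS)-4-hydroxy-6,10-dimethyl-3-methylidene-3a,4,8,9-tetrahydrocyclodeca[b]furan-2,5(3H,11aH)-dione; 28 (2S,3S)-2,3-dimethyloxirane-2-carboxylic acid
Product: 30 (3aS,4R,6Z,10Z,11aS)-6,10-dimethyl-3-methylidene-2,5-dioxo-2,3,3a,4,5,8,9,11a-octahydrocyclodeca[b]furan-4-yl (2S,3S)-2,3-dimethyloxirane-2-carboxylate, via mixed anhydride 29 (not isolated)
Conditions: 28, 2,4,6-trichlorobenzoyl chloride, Et3N, THF, 0 °C; then 24, DMAP, toluene, 23 °C
Reagents that add atoms: none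
Why: Yamaguchi esterification should acylate the hindered secondary α-hydroxy ketone at oxygen with retention at C8, and the epoxy acid has no α-hydrogen and cannot epimerise.

**Compound list**

1 | neryl acetate, (2Z)-3,7-dimethylocta-2,6-dien-1-yl acetate | CC(C)=CCC/C(C)=C\COC(C)=O | starting material
2 | ozonide, (2Z)-5-(5,5-dimethyl-1,2,4-trioxolan-3-yl)-3-methylpent-2-en-1-yl acetate | CC(=O)OC/C=C(/C)CCC1OOC(C)(C)O1 | intermediate
3 | (2Z)-3-methyl-6-oxohex-2-en-1-yl acetate | CC(=O)OC/C=C(/C)CCC=O | intermediate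
4 | (2Z,6Z)-7-iodo-3-methylocta-2,6-dien-1-yl acetate | C/C(I)=C/CC/C(C)=C\COC(C)=O | intermediate
5 | (2Z,6Z)-7-iodo-3-methylocta-2,6-dien-1-ol | C/C(I)=C/CC/C(C)=C\CO | intermediate
6 | (2Z,6Z)-7-iodo-3-methylocta-2,6-dienal | C/C(I)=C/CC/C(C)=C\C=O | intermediate
7 | trimethyl(prop-2-yn-1-yloxy)silane | C#CCO[Si](C)(C)C | starting material
8 | zinc acetylide, methyl{3-[(trimethylsilyl)oxy]prop-1-yn-1-yl}zinc | C[Zn]C#CCO[Si](C)(C)C | intermediate
9 | silyl ether adduct, (4S,5Z,9Z)-10-iodo-6-methyl-1-[(trimethylsilyl)oxy]undeca-5,9-dien-2-yn-4-ol | C/C(I)=C/CC/C(C)=C\[C@H](O)C#CCO[Si](C)(C)C | intermediate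
10 | (4S,5Z,9Z)-10-iodo-6-methylundeca-5,9-dien-2-yne-1,4-diol | C/C(I)=C/CC/C(C)=C\[C@H](O)C#CCO | intermediate
11 | (2Z,4R,5Z,9Z)-10-iodo-6-methylundeca-2,5,9-triene-1,4-diol | C/C(I)=C/CC/C(C)=C\[C@H](O)/C=C\CO | intermediate
12 | (1S,2Z,6Z)-1-[(2R,3S)-3-(hydroxymethyl)oxiran-2-yl]-7-iodo-3-methylocta-2,6-dien-1-ol (cis-epoxide, threo to the carbinol) | C/C(I)=C/CC/C(C)=C\[C@H](O)[C@H]1O[C@H]1CO | intermediate
13 | (1S,2Z,6Z)-7-iodo-3-methyl-1-[(2R,3S)-3-{[(triethylsilyl)oxy]methyl}oxiran-2-yl]octa-2,6-dien-1-ol | C/C(I)=C/CC/C(C)=C\[C@H](O)[C@H]1O[C@H]1CO[Si](CC)(CC)CC | intermediate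
14 | 2-(diethoxyphosphoryl)acetic acid | OC(=O)CP(=O)(OCC)OCC | starting material
15 | (1S,2Z,6Z)-7-iodo-3-methyl-1-[(2R,3S)-3-{[(triethylsilyl)oxy]methyl}oxiran-2-yl]octa-2,6-dien-1-yl 2-(diethoxyphosphoryl)acetate | C/C(I)=C/CC/C(C)=C\[C@H](OC(=O)CP(=O)(OCC)OCC)[C@H]1O[C@H]1CO[Si](CC)(CC)CC | intermediate
16 | phosphono lactone, diethyl {(4R,5S)-4-[(1R)-1-hydroxy-2-[(triethylsilyl)oxy]ethyl]-5-[(1Z,5Z)-6-iodo-2-methylhepta-1,5-dien-1-yl]-2-oxooxolan-3-yl}phosphonate (C3 epimers) | CCOP(=O)(OCC)C1C(=O)O[C@@H](/C=C(/C)CC/C=C(/C)I)[C@H]1[C@@H](O)CO[Si](CC)(CC)CC | intermediate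
17 | (4R,5S)-4-[(1R)-1-hydroxy-2-[(triethylsilyl)oxy]ethyl]-5-[(1Z,5Z)-6-iodo-2-methylhepta-1,5-dien-1-yl]-3-methylideneoxolan-2-one (4,5-cis) | C=C1C(=O)O[C@@H](/C=C(/C)CC/C=C(/C)I)[C@H]1[C@@H](O)CO[Si](CC)(CC)CC | intermediate
18 | (4S,5S)-4-[(1R)-1-[(tert-butyldimethylsilyl)oxy]-2-[(triethylsilyl)oxy]ethyl]-5-[(1Z,5Z)-6-iodo-2-methylhepta-1,5-dien-1-yl]-3-methylideneoxolan-2-one | C=C1C(=O)O[C@@H](/C=C(/C)CC/C=C(/C)I)[C@H]1[C@@H](O[Si](C)(C)C(C)(C)C)CO[Si](CC)(CC)CC | intermediate
19 | alkoxysulfonium salt, {(2R)-2-[(tert-butyldimethylsilyl)oxy]-2-[(2S,3S)-2-[(1Z,5Z)-6-iodo-2-methylhepta-1,5-dien-1-yl]-4-methylidene-5-oxooxolan-3-yl]ethoxy}dimethylsulfonium chloride | C=C1C(=O)O[C@@H](/C=C(/C)CC/C=C(/C)I)[C@H]1[C@@H](O[Si](C)(C)C(C)(C)C)CO[S+](C)C.[Cl-] | intermediate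
20 | (2R)-2-[(tert-butyldimethylsilyl)oxy]-2-[(2S,3S)-2-[(1Z,5Z)-6-iodo-2-methylhepta-1,5-dien-1-yl]-4-methylidene-5-oxooxolan-3-yl]acetaldehyde | C=C1C(=O)O[C@@H](/C=C(/C)CC/C=C(/C)I)[C@H]1[C@@H](O[Si](C)(C)C(C)(C)C)C=O | intermediate
21 | alkenylchromium, the (Z)-alkenyl–CrCl2 species from 20 with chromium in place of iodine (trivalent chromium) | C=C1C(=O)O[C@@H](/C=C(/C)CC/C=C(/C)[Cr](Cl)Cl)[C@H]1[C@@H](O[Si](C)(C)C(C)(C)C)C=O | intermediate
22 | (3aS,4R,6Z,10Z,11aS)-4-[(tert-butyldimethylsilyl)oxy]-5-hydroxy-6,10-dimethyl-3-methylidene-3a,4,5,8,9,11a-hexahydrocyclodeca[b]furan-2(3H)-one (both C5 epimers) | C=C1C(=O)O[C@H]2/C=C(/C)CC/C=C(/C)C(O)[C@H](O[Si](C)(C)C(C)(C)C)[C@@H]12 | intermediate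
23 | (3aS,4R,6Z,10Z,11aS)-4-[(tert-butyldimethylsilyl)oxy]-6,10-dimethyl-3-methylidene-3a,4,8,9-tetrahydrocyclodeca[b]furan-2,5(3H,11aH)-dione | C=C1C(=O)O[C@H]2/C=C(/C)CC/C=C(/C)C(=O)[C@H](O[Si](C)(C)C(C)(C)C)[C@@H]12 | intermediate
24 | (3aR,4R,6Z,10Z,11aS)-4-hydroxy-6,10-dimethyl-3-methylidene-3a,4,8,9-tetrahydrocyclodeca[b]furan-2,5(3H,11aH)-dione | C=C1C(=O)O[C@H]2/C=C(/C)CC/C=C(/C)C(=O)[C@H](O)[C@@H]12 | intermediate
25 | angelic acid, (2Z)-2-methylbut-2-enoic acid | C/C=C(/C)C(=O)O | starting material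
26 | (2Z)-2-methylbut-2-en-1-ol | C/C=C(/C)CO | intermediate
27 | [(2R,3S)-2,3-dimethyloxiran-2-yl]methanol | OC[C@@]1(C)O[C@H]1C | intermediate
28 | (2S,3S)-2,3-dimethyloxirane-2-carboxylic acid | OC(=O)[C@@]1(C)O[C@H]1C | intermediate
29 | mixed anhydride, (2S,3S)-2,3-dimethyloxirane-2-carboxylic 2,4,6-trichlorobenzoic anhydride | O=C(OC(=O)[C@@]1(C)O[C@H]1C)c1c(Cl)cc(Cl)cc1Cl | intermediate
30 | (3aS,4R,6Z,10Z,11aS)-6,10-dimethyl-3-methylidene-2,5-dioxo-2,3,3a,4,5,8,9,11a-octahydrocyclodeca[b]furan-4-yl (2S,3S)-2,3-dimethyloxirane-2-carboxylate | C=C1C(=O)O[C@H]2/C=C(/C)CC/C=C(/C)C(=O)[C@H](OC(=O)[C@@]3(C)O[C@H]3C)[C@@H]12 | target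

**Step count**

Total steps: 19. Longest linear sequence: 16 steps (steps 1–15 and 19); steps 16–18 make the acid side chain.

**Steps most likely to fail**

Step 10 (proposed new method). The stabilised carbanion may be too weak a nucleophile to open the 2,3-disubstituted epoxide, it may open it at C8 in the 6-endo mode, or the transient C8 alkoxide may shift the silyl group or translactonise. The fallback uses known chemistry, sets out from 13 and comes back at 17. It brings in C11 by an intermolecular, hydroxyl-directed SN2 opening with the same inversion at C7, and closes the lactone at oxygen afterwards.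
- Silylation of 13 (TBSOTf, 2,6-lutidine) gives the bis-silyl ether F1, and selective methanolysis of the primary triethylsilyl ether (PPTS, MeOH, 0 °C) gives the primary epoxy alcohol F2.
- Diethyl[(trimethylsilyl)ethynyl]aluminium in toluene at 0 °C opens the 2,3-epoxy alcohol at the carbon remote from the free hydroxyl (C7) with inversion, to give the alkynyl diol F3.
- 2,2-Dimethoxypropane/PPTS gives the acetonide F4. Hydroboration of the silylalkyne with dicyclohexylborane followed by NaOH/H2O2 gives the carboxylic acid F5.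
- Bu4NF frees the C6 hydroxyl, which lactonises on acidification to the cis-lactone F6.
- LiHMDS and dimethylmethylideneammonium iodide give the Mannich base F7, MeI gives the ammonium iodide F8, and NaHCO3 eliminates it to the methylene lactone F9.
- Aqueous acetic acid removes the acetonide to give the diol F10, and Et3SiCl/imidazole at −78 °C silylates the primary hydroxyl to give 17.

Step 13. Oligomerisation may outrun closure of the ten-membered ring, or the alkenylchromium may be protonated before it reaches the aldehyde. The fallback sets out from 18 and comes back at 23. It forms the same C9–C10 bond at the ketone oxidation level by a palladium-catalysed intramolecular acylation of an alkenylstannane (Stille type).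
- Hexamethylditin and Pd(PPh3)4 (zerovalent palladium) in toluene convert 18 into the alkenylstannane F11.
- Swern oxidation of the primary triethylsilyl ether gives the aldehyde F12, and NaClO2/NaH2PO4/2-methylbut-2-ene gives the acid F13.
- 1-Chloro-N,N,2-trimethylprop-1-en-1-amine gives the acid chloride F14 under neutral conditions.
- Slow addition of F14 to Pd2(dba)3/tri(2-furyl)phosphine in toluene at high dilution closes the ring to the Z enone 23.

Step 7. Poor facial selectivity may result if the tartrate and the C6 centre prove mismatched, or if the secondary hydroxyl binds titanium and misdirects the oxidant. The fallback sets out from 6 and comes back at 15. It uses the opposite C6 configuration, for which the same tartrate is then the matched partner, and corrects C6 at the esterification.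
- Alkynylation of 6 with 7 under (S,S)-ProPhenol/Me2Zn gives the epimeric silyl ether adduct F15, and methanolysis gives the (4R)-ynediol F16.
- Lindlar semihydrogenation gives the (4S)-enediol F17.
- Ti(OiPr)4/L-(+)-diethyl tartrate/t-BuOOH gives the erythro epoxy diol F18, with the same epoxide configuration as in 12.
- Et3SiCl/imidazole gives the primary silyl ether F19.
- Mitsunobu esterification of F19 with 14 (PPh3, diisopropyl azodicarboxylate, toluene, 0 °C) inverts C6 and gives 15.

**Further compounds**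

F1 | step 10 | tert-butyl{[(1S,2Z,6Z)-7-iodo-3-methyl-1-[(2S,3S)-3-{[(triethylsilyl)oxy]methyl}oxiran-2-yl]octa-2,6-dien-1-yl]oxy}dimethylsilane | C/C(I)=C/CC/C(C)=C\[C@H](O[Si](C)(C)C(C)(C)C)[C@H]1O[C@H]1CO[Si](CC)(CC)CC
F2 | step 10 | {(2S,3S)-3-[(1S,2Z,6Z)-1-[(tert-butyldimethylsilyl)oxy]-7-iodo-3-methylocta-2,6-dien-1-yl]oxiran-2-yl}methanol | C/C(I)=C/CC/C(C)=C\[C@H](O[Si](C)(C)C(C)(C)C)[C@H]1O[C@H]1CO
F3 | step 10 | (2R,3R,4S,5Z,9Z)-4-[(tert-butyldimethylsilyl)oxy]-10-iodo-6-methyl-3-[(trimethylsilyl)ethynyl]undeca-5,9-diene-1,2-diol | C/C(I)=C/CC/C(C)=C\[C@H](O[Si](C)(C)C(C)(C)C)[C@H](C#C[Si](C)(C)C)[C@@H](O)CO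
F4 | step 10 | acetonide of F3 (2,2-dimethyl-1,3-dioxolane across the 1,2-diol) | C/C(I)=C/CC/C(C)=C\[C@H](O[Si](C)(C)C(C)(C)C)[C@H](C#C[Si](C)(C)C)[C@@H]1COC(C)(C)O1
F5 | step 10 | carboxylic acid from F4 (CH2CO2H in place of the silylethynyl group) | C/C(I)=C/CC/C(C)=C\[C@H](O[Si](C)(C)C(C)(C)C)[C@H](CC(=O)O)[C@@H]1COC(C)(C)O1
F6 | step 10 | 4,5-cis-4-(2,2-dimethyl-1,3-dioxolan-4-yl)-5-[(1Z,5Z)-6-iodo-2-methylhepta-1,5-dien-1-yl]oxolan-2-one | C1C(=O)O[C@@H](/C=C(/C)CC/C=C(/C)I)[C@H]1[C@@H]2COC(C)(C)O2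
F7 | step 10 | 3-[(dimethylamino)methyl] derivative of F6 (C3 epimers) | CN(C)CC1C(=O)O[C@@H](/C=C(/C)CC/C=C(/C)I)[C@H]1[C@@H]2COC(C)(C)O2
F8 | step 10 | trimethylammonium iodide of F7 | C[N+](C)(C)CC1C(=O)O[C@@H](/C=C(/C)CC/C=C(/C)I)[C@H]1[C@@H]2COC(C)(C)O2.[I-]
F9 | step 10 | 3-methylidene derivative of F6 | C=C1C(=O)O[C@@H](/C=C(/C)CC/C=C(/C)I)[C@H]1[C@@H]2COC(C)(C)O2
F10 | step 10 | (4R,5S)-4-[(1R)-1,2-dihydroxyethyl]-5-[(1Z,5Z)-6-iodo-2-methylhepta-1,5-dien-1-yl]-3-methylideneoxolan-2-one | C=C1C(=O)O[C@@H](/C=C(/C)CC/C=C(/C)I)[C@H]1[C@@H](O)CO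
F11 | step 13 | alkenylstannane from 18 (trimethylstannyl in place of iodine, Z) | C=C1C(=O)O[C@@H](/C=C(/C)CC/C=C(/C)[Sn](C)(C)C)[C@H]1[C@@H](O[Si](C)(C)C(C)(C)C)CO[Si](CC)(CC)CC
F12 | step 13 | aldehyde from F11 (trimethylstannyl analogue of 20) | C=C1C(=O)O[C@@H](/C=C(/C)CC/C=C(/C)[Sn](C)(C)C)[C@H]1[C@@H](O[Si](C)(C)C(C)(C)C)C=O
F13 | step 13 | carboxylic acid from F12 | C=C1C(=O)O[C@@H](/C=C(/C)CC/C=C(/C)[Sn](C)(C)C)[C@H]1[C@@H](O[Si](C)(C)C(C)(C)C)C(=O)O
F14 | step 13 | acid chloride from F13 | C=C1C(=O)O[C@@H](/C=C(/C)CC/C=C(/C)[Sn](C)(C)C)[C@H]1[C@@H](O[Si](C)(C)C(C)(C)C)C(=O)Cl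
F15 | step 7 | (4R)-epimer of 9 | C/C(I)=C/CC/C(C)=C\[C@@H](O)C#CCO[Si](C)(C)C
F16 | step 7 | (4R,5Z,9Z)-10-iodo-6-methylundeca-5,9-dien-2-yne-1,4-diol | C/C(I)=C/CC/C(C)=C\[C@@H](O)C#CCO
F17 | step 7 | (2Z,4S,5Z,9Z)-10-iodo-6-methylundeca-2,5,9-triene-1,4-diol | C/C(I)=C/CC/C(C)=C\[C@@H](O)/C=C\CO
F18 | step 7 | (1R,2Z,6Z)-1-[(2R,3S)-3-(hydroxymethyl)oxiran-2-yl]-7-iodo-3-methylocta-2,6-dien-1-ol | C/C(I)=C/CC/C(C)=C\[C@@H](O)[C@H]1O[C@H]1CO
F19 | step 7 | (1R,2Z,6Z)-7-iodo-3-methyl-1-[(2R,3S)-3-{[(triethylsilyl)oxy]methyl}oxiran-2-yl]octa-2,6-dien-1-ol | C/C(I)=C/CC/C(C)=C\[C@@H](O)[C@H]1O[C@H]1CO[Si](CC)(CC)CC
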